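**Retrosynthetic overview**

1. Target 20 ← 19 (cleavage of the ring C MOM ether) ← 18 (Teuber oxidation of the ring A phenol to the para-quinone) ← 17 (debenzylation).
2. 17 ← 15: the 18-membered ring is opened at the sp3–sp2 bond between the bridge CH2 and the ipso carbon of para-phenylene ring B. The plan rests on this bond, because its alkyl side can be grown from a vinyl group on the crowded ring A carbon that lies between the benzyloxy carbon and the ring D aryloxy carbon (9-BBN hydroboration, then B-alkyl Suzuki–Miyaura closure onto the ring B bromide).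
3. 15 ← aldehyde 14 (methylenation) ← phenol 13 + fluoro aldehyde 4 (SNAr forms the ring A–O–ring D ether and leaves the ring B bromide alone).
4. 13 ← phosphonium salt 6 + aldehyde 10 (Wittig, then diimide: ring C–ring D bridge); 10 ← 8 + 9 (Chan–Lam: ring B–O–ring C ether).
5. Ring order: rings A, B, C and D are bought as benzene rings; the only ring formed is the 18-membered macrocycle (step 10); the ring A quinone is unveiled afterwards.

Key step: step 10

Remark: ring A is brought in as a fluoro aldehyde (from commercial 5-fluoro-2-methoxyphenol), because a copper-mediated etherification of a bromo aldehyde could also engage the ring B bromide. Ring D comes from commercial 3-hydroxybenzyl alcohol. Stilbene 12 is expected as an E/Z mixture; step 7 removes the double bond, so the mixture is carried on and its SMILES is written without geometry.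

**Route**

Step 1
Reactants: 1 5-fluoro-2-methoxyphenol
Product: 2 2-(benzyloxy)-4-fluoro-1-methoxybenzene
Conditions: BnBr, K2CO3, DMF, rt
Reagents that add atoms: benzyl bromide, BrCc1ccccc1
Why: Williamson etherification (SN2) of the only phenoxide with benzyl bromide.

Step 2
Reactants: 2 2-(benzyloxy)-4-fluoro-1-methoxybenzene
Product: 4 2-(benzyloxy)-6-fluoro-3-methoxybenzaldehyde, via aryllithium 3 (not isolated)
Conditions: n-BuLi, THF, −78 °C; then DMF, −78 °C to rt; aq. NH4Cl
Reagents that add atoms: n-butyllithium, CCCC[Li] (lithium of intermediate 3); N,N-dimethylformamide, CN(C)C=O (formyl group of 4)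
Why: Directed ortho-metalation takes the ring hydrogen flanked by fluorine and the benzyloxy oxygen, the most acidic position, and the aryllithium, kept cold to prevent loss of LiF, is formylated by DMF.

Step 3
Reactants: 5 3-hydroxybenzyl alcohol
Product: 6 (3-hydroxybenzyl)triphenylphosphonium bromide
Conditions: PPh3·HBr, MeCN, reflux
Reagents that add atoms: triphenylphosphine hydrobromide, [Br-].[PH+](c1ccccc1)(c1ccccc1)c1ccccc1
Why: Acid-mediated substitution of the benzylic hydroxyl by triphenylphosphine gives the benzylic phosphonium salt, and the phenol does not react.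

Step 4
Reactants: 7 3,4-dihydroxybenzaldehyde
Product: 8 3-hydroxy-4-(methoxymethoxy)benzaldehyde
Conditions: MOMCl (1.0 equiv), K2CO3, acetone, 0 °C to rt
Reagents that add atoms: chloromethyl methyl ether, COCCl
Why: Regioselective Williamson-type alkylation, since the 4-hydroxyl para to the formyl group is the more acidic phenol and is the one deprotonated and alkylated with one equivalent of a weak base.

Step 5
Reactants: 8 3-hydroxy-4-(methoxymethoxy)benzaldehyde; 9 4-bromophenylboronic acid
Product: 10 3-(4-bromophenoxy)-4-(methoxymethoxy)benzaldehyde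
Conditions: Cu(OAc)2 (1 equiv, re-oxidised by air), pyridine, 4 Å MS, CH2Cl2, air, rt
Reagents that add atoms: none
Why: Chan–Lam oxidative O-arylation of the phenol by the arylboronic acid at room temperature, under which the aryl bromide, the aldehyde and the MOM ether are inert.

Step 6
Reactants: 6 (3-hydroxybenzyl)triphenylphosphonium bromide; 10 3-(4-bromophenoxy)-4-(methoxymethoxy)benzaldehyde
Product: 12 3-{2-[3-(4-bromophenoxy)-4-(methoxymethoxy)phenyl]ethenyl}phenol (E/Z mixture), via phenolate ylide 11 (not isolated)
Conditions: KOtBu (2.2 equiv), THF, 0 °C; then 10, 0 °C to rt; aq. NH4Cl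
Reagents that add atoms: potassium tert-butoxide, CC(C)(C)[O-].[K+] (potassium of intermediate 11 only)
Why: Wittig olefination in which two equivalents of base form the phenolate-bearing semi-stabilised benzylic ylide, which condenses with the only aldehyde present.

Step 7
Reactants: 12 3-{2-[3-(4-bromophenoxy)-4-(methoxymethoxy)phenyl]ethenyl}phenol (E/Z mixture)
Product: 13 3-{2-[3-(4-bromophenoxy)-4-(methoxymethoxy)phenyl]ethyl}phenol
Conditions: TsNHNH2 (excess, in portions), NaOAc, THF/H2O, reflux
Reagents that add atoms: none
Why: Diimide reduction, in which HN=NH formed by thermal decomposition of the sulfonyl hydrazide delivers two hydrogens concertedly to the C=C bond and leaves the aryl bromide, the aryl ethers and the acetate-buffered MOM acetal untouched.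

Step 8
Reactants: 13 3-{2-[3-(4-bromophenoxy)-4-(methoxymethoxy)phenyl]ethyl}phenol; 4 2-(benzyloxy)-6-fluoro-3-methoxybenzaldehyde
Product: 14 2-(benzyloxy)-6-(3-{2-[3-(4-bromophenoxy)-4-(methoxymethoxy)phenyl]ethyl}phenoxy)-3-methoxybenzaldehyde
Conditions: K2CO3, DMF, 120 °C
Reagents that add atoms: none
Why: Nucleophilic aromatic substitution (addition–elimination through a Meisenheimer adduct) of the fluoride ortho to the formyl group by the ring D phenoxide, while the unactivated ring B bromide cannot react without a transition metal.

Step 9
Reactants: 14 2-(benzyloxy)-6-(3-{2-[3-(4-bromophenoxy)-4-(methoxymethoxy)phenyl]ethyl}phenoxy)-3-methoxybenzaldehyde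
Product: 15 2-(benzyloxy)-4-(3-{2-[3-(4-bromophenoxy)-4-(methoxymethoxy)phenyl]ethyl}phenoxy)-3-ethenyl-1-methoxybenzene
Conditions: Ph3PCH3Br, KOtBu, THF, 0 °C to rt
Reagents that add atoms: methyltriphenylphosphonium bromide, C[P+](c1ccccc1)(c1ccccc1)c1ccccc1.[Br-]
Why: Wittig methylenation of a non-enolisable aldehyde, since the small unstabilised ylide still reaches the carbonyl between the two ortho oxygen substituents and the aryl bromide and ethers are inert to it.

Step 10
Reactants: 15 2-(benzyloxy)-4-(3-{2-[3-(4-bromophenoxy)-4-(methoxymethoxy)phenyl]ethyl}phenoxy)-3-ethenyl-1-methoxybenzene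
Product: 17 macrocycle with ring A as benzyl-protected guaiacol and ring C as MOM ether, via alkylborane 16 (not isolated)
Conditions: 9-BBN, THF, 0 °C to 50 °C; H2O quench; then slow addition to PdCl2(dppf) (cat.), AsPh3, Cs2CO3, DMF/THF/H2O, 60 °C, high dilution
Reagents that add atoms: 9-borabicyclo[3.3.1]nonane, C1CC2CCCC(C1)B2 (boron fragment of intermediate 16; only its hydrogen stays in 17)
Why: 9-BBN adds across the ring A vinyl group with boron on the terminal carbon to give primary alkylborane 16; zerovalent palladium formed from PdCl2(dppf) then inserts into the ring B C–Br bond, Cs2CO3 and water activate boron for transfer of the primary alkyl group to palladium, and reductive elimination forms the CH2–aryl bond. The closest known reaction type is the B-alkyl Suzuki–Miyaura coupling used as a macrocyclisation. The 18-membered ring is closed end to end at this sp3–sp2 bond, by intramolecular transmetalation between the arylpalladium terminus and the alkylborane terminus of one chain, under slow addition and high dilution. No stereocentre is formed. The step needs anti-Markovnikov hydroboration, which the bulk of 9-BBN and the two ortho substituents of the styrene secure, and ring closure in preference to oligomerisation and β-hydride elimination, which the single bromide, the single borane, dilution and the wide bite angle of dppf favour.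

Step 11
Reactants: 17 macrocycle with ring A as benzyl-protected guaiacol and ring C as MOM ether
Product: 18 macrocyclic ring A phenol (ring C still MOM ether)
Conditions: H2 (1 atm), 10% Pd/C, EtOAc/EtOH, rt
Reagents that add atoms: none
Why: Catalytic hydrogenolysis of the benzyl aryl ether, with no alkene or carbon–halogen bond left to reduce and the MOM acetal, methyl ether and diaryl ethers inert.

Step 12
Reactants: 18 macrocyclic ring A phenol (ring C still MOM ether)
Product: 19 macrocyclic methoxy-para-quinone with ring C as MOM ether
Conditions: K2NO(SO3)2 (Fremy's salt, 3 equiv), KH2PO4 buffer, acetone/H2O, rt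
Reagents that add atoms: potassium nitrosodisulfonate, [K+].[K+].[O]N(S(=O)(=O)[O-])S(=O)(=O)[O-]
Why: Teuber oxidation, in which one nitroxyl radical abstracts the phenolic hydrogen and a second adds at the free para position and leaves as imidodisulfonate to give the para-quinone; the ring A phenol is the only free phenol and both its ortho positions are blocked.

Step 13
Reactants: 19 macrocyclic methoxy-para-quinone with ring C as MOM ether
Product: 20 target CNP0332646.0
Conditions: TFA, CH2Cl2, 0 °C to rt; aqueous work-up
Reagents that add atoms: none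
Why: Acid-catalysed cleavage of the aryl MOM acetal through the methoxymethyl oxocarbenium ion, in a medium that holds no nucleophile able to displace the methoxy or aryloxy group of the quinone by addition–elimination.

**Compound list**

1 | 5-fluoro-2-methoxyphenol | COc1ccc(F)cc1O | starting material
2 | 2-(benzyloxy)-4-fluoro-1-methoxybenzene | COc1ccc(F)cc1OCc1ccccc1 | intermediate
3 | [2-(benzyloxy)-6-fluoro-3-methoxyphenyl]lithium | COc1ccc(F)c([Li])c1OCc1ccccc1 | intermediate (not isolated)
4 | 2-(benzyloxy)-6-fluoro-3-methoxybenzaldehyde | COc1ccc(F)c(C=O)c1OCc1ccccc1 | intermediate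
5 | 3-hydroxybenzyl alcohol | OCc1cccc(O)c1 | starting material
6 | (3-hydroxybenzyl)triphenylphosphonium bromide | [Br-].Oc1cccc(C[P+](c2ccccc2)(c2ccccc2)c2ccccc2)c1 | intermediate
7 | 3,4-dihydroxybenzaldehyde | O=Cc1ccc(O)c(O)c1 | starting material
8 | 3-hydroxy-4-(methoxymethoxy)benzaldehyde | COCOc1ccc(C=O)cc1O | intermediate
9 | 4-bromophenylboronic acid | OB(O)c1ccc(Br)cc1 | starting material
10 | 3-(4-bromophenoxy)-4-(methoxymethoxy)benzaldehyde | COCOc1ccc(C=O)cc1Oc1ccc(Br)cc1 | intermediate
11 | potassium 3-[(triphenylphosphoranylidene)methyl]phenolate (phenolate ylide) | [K+].[O-]c1cccc(C=P(c2ccccc2)(c2ccccc2)c2ccccc2)c1 | intermediate (not isolated)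
12 | 3-{2-[3-(4-bromophenoxy)-4-(methoxymethoxy)phenyl]ethenyl}phenol, E/Z mixture | COCOc1ccc(C=Cc2cccc(O)c2)cc1Oc1ccc(Br)cc1 | intermediate
13 | 3-{2-[3-(4-bromophenoxy)-4-(methoxymethoxy)phenyl]ethyl}phenol | COCOc1ccc(CCc2cccc(O)c2)cc1Oc1ccc(Br)cc1 | intermediate
14 | 2-(benzyloxy)-6-(3-{2-[3-(4-bromophenoxy)-4-(methoxymethoxy)phenyl]ethyl}phenoxy)-3-methoxybenzaldehyde | COc1ccc(Oc2cccc(CCc3ccc(OCOC)c(Oc4ccc(Br)cc4)c3)c2)c(C=O)c1OCc1ccccc1 | intermediate
15 | 2-(benzyloxy)-4-(3-{2-[3-(4-bromophenoxy)-4-(methoxymethoxy)phenyl]ethyl}phenoxy)-3-ethenyl-1-methoxybenzene (seco vinyl arene, key-step precursor) | COc1ccc(Oc2cccc(CCc3ccc(OCOC)c(Oc4ccc(Br)cc4)c3)c2)c(C=C)c1OCc1ccccc1 | intermediate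
16 | B-alkyl-9-BBN adduct of 15 (boron on the terminal carbon of the former vinyl group) | COc1ccc(Oc2cccc(CCc3ccc(OCOC)c(Oc4ccc(Br)cc4)c3)c2)c(CCB2C3CCCC2CCC3)c1OCc1ccccc1 | intermediate (not isolated)
17 | 18-membered macrocycle, ring A as benzyl-protected guaiacol, ring C as MOM ether | COc1ccc2c(CCc3ccc(cc3)Oc3cc(ccc3OCOC)CCc3cccc(c3)O2)c1OCc1ccccc1 | intermediate
18 | macrocyclic ring A phenol, ring C as MOM ether | COc1ccc2c(CCc3ccc(cc3)Oc3cc(ccc3OCOC)CCc3cccc(c3)O2)c1O | intermediate
19 | macrocyclic methoxy-para-quinone, ring C as MOM ether | COC1=CC(=O)C2=C(CCc3ccc(cc3)Oc3cc(ccc3OCOC)CCc3cccc(c3)O2)C1=O | intermediate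
20 | CNP0332646.0 (macrocyclic methoxy-para-quinone with free ring C phenol; no stereocentre) | COC1=CC(=O)C2=C(CCc3ccc(cc3)Oc3cc(ccc3O)CCc3cccc(c3)O2)C1=O | target

**Step count and risks**

Total step count: 13. Longest linear sequence: 10 steps (steps 4 to 13, from 7).

Steps most likely to fail:

1. Step 10. The chain may couple between molecules and oligomerise instead of closing, or the alkylpalladium intermediate may undergo β-hydride elimination or protodeboronation before reductive elimination. The fallback sets out from 15 and comes back at 18. An intramolecular Mizoroki–Heck reaction of 15 (Pd(OAc)2, P(o-tol)3, Et3N, DMF, 100 °C, high dilution) should give the macrocyclic (E)-stilbene with a ring A–CH=CH–ring B bridge F1, with no alkylmetal species involved. Hydrogenation (H2, Pd/C) should then saturate the bridge and cleave the benzyl ether in one operation to give 18.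

2. Step 8. The substitution may be slow, because the fluoroarene is electron-rich and the formyl group between two ortho substituents is twisted out of conjugation, and the aldehyde may degrade at the temperature needed. The fallback sets out from 4 (with 13) and comes back at 14. It swaps the activating group for a linear, base-stable nitrile: 4 is converted (I2, aqueous NH3, THF, rt) into 2-(benzyloxy)-6-fluoro-3-methoxybenzonitrile F2. SNAr of F2 with 13 (K2CO3, DMSO, 100–130 °C) should give the diaryl ether nitrile F3. Reduction with i-Bu2AlH (toluene, −78 °C, dilute aqueous acid work-up) should return aldehyde 14.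

3. Step 13. Under acid the quinone may lose or exchange its aryloxy or methoxy group, which would open the macrocycle at the ring A–O–ring D bond, or the liberated phenol may add to the quinone. The fallback sets out from 19 and comes back at 20. Na2S2O4 (THF/H2O) should reduce 19 to the hydroquinone with ring C as MOM ether F4. HCl in MeOH should remove the MOM group at this robust arene stage to give the hydroquinone with free ring C phenol F5. Ag2O (MgSO4, CH2Cl2, rt) should then re-oxidise only the hydroquinone to give 20.

**Further compounds**

F1 | step 10 | macrocyclic (E)-stilbene with ring A–CH=CH–ring B bridge, ring A benzyl ether, ring C MOM ether | COc1ccc2c(/C=C/c3ccc(cc3)Oc3cc(ccc3OCOC)CCc3cccc(c3)O2)c1OCc1ccccc1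
F2 | step 8 | 2-(benzyloxy)-6-fluoro-3-methoxybenzonitrile | COc1ccc(F)c(C#N)c1OCc1ccccc1
F3 | step 8 | 2-(benzyloxy)-6-(3-{2-[3-(4-bromophenoxy)-4-(methoxymethoxy)phenyl]ethyl}phenoxy)-3-methoxybenzonitrile | COc1ccc(Oc2cccc(CCc3ccc(OCOC)c(Oc4ccc(Br)cc4)c3)c2)c(C#N)c1OCc1ccccc1
F4 | step 13 | macrocyclic hydroquinone with ring C as MOM ether | COc1cc(O)c2c(CCc3ccc(cc3)Oc3cc(ccc3OCOC)CCc3cccc(c3)O2)c1O
F5 | step 13 | macrocyclic hydroquinone with free ring C phenol | COc1cc(O)c2c(CCc3ccc(cc3)Oc3cc(ccc3O)CCc3cccc(c3)O2)c1O
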